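**Plan**
- Cuts (labdane numbering): the epoxide goes back to the Z-C13=C14 olefin; ring C is cut at C13=C14 (ring-closing metathesis), O–C15 (allyl ether) and C12–C13 (B-alkyl Suzuki coupling); C3–Br goes back to a C3 ketone through the C2=C3 bromoalkene; one C4 methyl and H-5 come from reductive methylation of a 4-en-3-one; last come C9–C10 of ring B, C9=C11 (cross-metathesis) and C5–C6 (aryl–alkyl bond).
- Enabling feature: in ring A the quaternary, methyl-bearing C10 lies para to C3 (CHBr in the target, C–OH in a phenol) and C4 already bears a methyl group, while C9 is the allylic CH next to the oxygenated C8. Ring A can therefore start as a 2,4-dimethylphenol whose para carbon C10 is alkylated by C9 of an allyl–iridium unit; this closes ring B and leaves C11=C12 as a vinyl group.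
- Forward order: arene (ring A) → chain C6–C9 with the C8 carbinol → allyl carbonate C11–C12 → ring B by dearomatisation → ring A reduced and methylated → C13 unit and O-allyl group → ring C by metathesis → epoxide → C3–Br.
- Stereochemistry: C8 from Sharpless epoxidation, kept through the 1,3-transposition; C9 from the iridium ligand and C10 from the chair closure; C5 from axial protonation in the dissolving-metal step; C13/C14 from peracid attack on the outer face of the folded oxocene; C3 from axial hydrogen delivery to the α-bromo radical.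

Key step: step 14

Numbering and assumption: labdane numbering is used for the bicyclic and tricyclic compounds (C3 = CHBr, C4 = CMe2, C5/C10 = ring fusion, C8 = ether carbon with methyl, C9 = its CH neighbour, C11–C15 = oxocane carbons, C13/C14 = epoxide), in which the target is 3S,5R,8R,9R,10S,13R,14S; the antipode of the phosphoramidite in step 14 is assigned from the empirical facial rule for linear (E)-allyl carbonates, and its mirror image would be taken if that rule does not hold for this substrate.

**Route**

Step 1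
Reactants: 1 2-bromo-1,3-dimethylbenzene
Product: 2 2-bromo-1,3-dimethyl-4-nitrobenzene
Conditions: fuming HNO3, AcOH, 0 °C → rt
Reagents that add atoms: nitric acid, O[N+](=O)[O-]
Why: Electrophilic aromatic nitration, in which both methyl groups direct to C4 (ortho to one, para to the other) and outweigh the weaker para direction of bromine toward C5.

Step 2
Reactants: 2 2-bromo-1,3-dimethyl-4-nitrobenzene
Product: 3 3-bromo-2,4-dimethylaniline
Conditions: H2 (1 atm), 5% Pt/C (sulfided), EtOAc, rt
Reagents that add atoms: none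
Why: Catalytic hydrogenation of a nitroarene over sulfided platinum on carbon, a catalyst that reduces the nitro group without hydrogenolysis of the aryl bromide.

Step 3
Reactants: 3 3-bromo-2,4-dimethylaniline
Product: 5 3-bromo-2,4-dimethylphenol, via arenediazonium hydrogen sulfate 4 (not isolated)
Conditions: NaNO2, aq H2SO4, 0 °C; then run into boiling aq H2SO4
Reagents that add atoms: water, O
Why: Diazotisation followed by thermal hydrolysis of the diazonium salt (phenol synthesis from an aniline), which leaves the aryl bromide and the methyl groups untouched.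

Step 4
Reactants: 5 3-bromo-2,4-dimethylphenol
Product: 6 (3-bromo-2,4-dimethylphenoxy)tri(propan-2-yl)silane
Conditions: TIPSCl, imidazole, DMF, rt
Reagents that add atoms: chlorotri(propan-2-yl)silane, CC(C)[Si](Cl)(C(C)C)C(C)C
Why: Silylation of the phenol with a bulky chlorosilane and imidazole gives an aryl silyl ether that withstands base, hydride, titanium alkoxide and metathesis conditions and is removed later with fluoride.

Step 5
Reactants: 6 (3-bromo-2,4-dimethylphenoxy)tri(propan-2-yl)silane; 7 but-3-en-2-ol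
Product: 8 4-{2,6-dimethyl-3-[tri(propan-2-yl)silyloxy]phenyl}butan-2-one
Conditions: Pd2(dba)3 (2.5 mol%), [HP(t-Bu)3]BF4 (6 mol%), Cy2NMe, 1,4-dioxane, 90 °C
Reagents that add atoms: none
Why: Heck reaction with an allylic alcohol: the arylpalladium species adds to the terminal alkene carbon and β-hydride elimination toward the carbinol carbon gives the enol and hence the methyl ketone, the bulky electron-rich phosphine being needed for the di-ortho-substituted bromide.

Step 6
Reactants: 8 4-{2,6-dimethyl-3-[tri(propan-2-yl)silyloxy]phenyl}butan-2-one; 9 triethyl phosphonoacetate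
Product: 10 ethyl (2E)-5-{2,6-dimethyl-3-[tri(propan-2-yl)silyloxy]phenyl}-3-methylpent-2-enoate
Conditions: NaH, THF, 0 °C → reflux
Reagents that add atoms: none
Why: Horner–Wadsworth–Emmons olefination of the methyl ketone, expected to favour the E enoate (ester trans to the larger arylethyl group); the minor Z isomer is removed by chromatography because olefin geometry fixes the configuration installed in step 8.

Step 7
Reactants: 10 ethyl (2E)-5-{2,6-dimethyl-3-[tri(propan-2-yl)silyloxy]phenyl}-3-methylpent-2-enoate
Product: 11 (2E)-5-{2,6-dimethyl-3-[tri(propan-2-yl)silyloxy]phenyl}-3-methylpent-2-en-1-ol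
Conditions: i-Bu2AlH, CH2Cl2, −78 °C; Rochelle salt work-up
Reagents that add atoms: none
Why: 1,2-Reduction of the conjugated ester by the aluminium hydride at low temperature gives the E allylic alcohol without touching the trisubstituted olefin or the silyl ether.

Step 8
Reactants: 11 (2E)-5-{2,6-dimethyl-3-[tri(propan-2-yl)silyloxy]phenyl}-3-methylpent-2-en-1-ol
Product: 12 [(2R,3R)-3-(2-{2,6-dimethyl-3-[tri(propan-2-yl)silyloxy]phenyl}ethyl)-3-methyloxiran-2-yl]methanol
Conditions: Ti(O-i-Pr)4 (10 mol%), D-(−)-diethyl tartrate (12 mol%), t-BuOOH, 4 Å MS, CH2Cl2, −20 °C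
Reagents that add atoms: tert-butyl hydroperoxide, CC(C)(C)OO
Why: Sharpless asymmetric epoxidation of an E trisubstituted allylic alcohol: with D-(−)-diethyl tartrate the titanium tartrate complex delivers oxygen to the face that gives the (2R,3R)-epoxy alcohol, which sets the future C8 as R.

Step 9
Reactants: 12 [(2R,3R)-3-(2-{2,6-dimethyl-3-[tri(propan-2-yl)silyloxy]phenyl}ethyl)-3-methyloxiran-2-yl]methanol
Product: 14 (3R)-5-{2,6-dimethyl-3-[tri(propan-2-yl)silyloxy]phenyl}-3-methylpent-1-en-3-ol, via epoxy iodide 13 (not isolated)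
Conditions: PPh3, I2, imidazole, THF, 0 °C; then Zn dust, AcOH, 0 °C → rt
Reagents that add atoms: none
Why: Appel-type iodination makes the primary iodide and zinc then effects reductive β-elimination with opening of the epoxide (1,3-transposition to the tertiary allylic alcohol), the C8–O bond and hence the configuration set in step 8 being untouched.

Step 10
Reactants: 15 (2Z)-but-2-ene-1,4-diol
Product: 16 (2Z)-but-2-ene-1,4-diyl dimethyl biscarbonate
Conditions: ClCO2Me, pyridine, CH2Cl2, 0 °C
Reagents that add atoms: methyl chloroformate, COC(=O)Cl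
Why: Acylation of both primary hydroxyl groups with the chloroformate under pyridine gives the symmetrical bis(carbonate) used as the metathesis partner.

Step 11
Reactants: 14 (3R)-5-{2,6-dimethyl-3-[tri(propan-2-yl)silyloxy]phenyl}-3-methylpent-1-en-3-ol; 16 (2Z)-but-2-ene-1,4-diyl dimethyl biscarbonate
Product: 17 (2E,4R)-6-{2,6-dimethyl-3-[tri(propan-2-yl)silyloxy]phenyl}-4-hydroxy-4-methylhex-2-en-1-yl methyl carbonate
Conditions: 16 (3 equiv), second-generation Hoveyda–Grubbs catalyst RuCl2(NHC)(=CH-C6H4-2-O-i-Pr) (NHC = 1,3-dimesitylimidazolidin-2-ylidene; 5 mol%), CH2Cl2, 40 °C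
Reagents that add atoms: none
Why: Olefin cross-metathesis between the vinyl group of the free tertiary allylic alcohol and an excess of the symmetrical Z olefin 16, expected to give the E disubstituted olefin, the quaternary carbinol centre and the aryl silyl ether being inert.

Step 12
Reactants: 17 (2E,4R)-6-{2,6-dimethyl-3-[tri(propan-2-yl)silyloxy]phenyl}-4-hydroxy-4-methylhex-2-en-1-yl methyl carbonate
Product: 18 (2E,4R)-6-{2,6-dimethyl-3-[tri(propan-2-yl)silyloxy]phenyl}-4-(methoxymethoxy)-4-methylhex-2-en-1-yl methyl carbonate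
Conditions: MOMCl, i-Pr2NEt, ClCH2CH2Cl, 50 °C
Reagents that add atoms: chloromethyl methyl ether, COCCl
Why: Alkylation of the tertiary alcohol with the reactive α-chloro ether under amine base (MOM ether formation), so that the C8 oxygen can neither attack the allyl–iridium unit nor be deprotonated in the later base steps.

Step 13
Reactants: 18 (2E,4R)-6-{2,6-dimethyl-3-[tri(propan-2-yl)silyloxy]phenyl}-4-(methoxymethoxy)-4-methylhex-2-en-1-yl methyl carbonate
Product: 19 (2E,4R)-6-(3-hydroxy-2,6-dimethylphenyl)-4-(methoxymethoxy)-4-methylhex-2-en-1-yl methyl carbonate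
Conditions: Bu4NF, AcOH, THF, 0 °C
Reagents that add atoms: none
Why: Fluoride-induced cleavage of the aryl silyl ether, buffered with acetic acid so that the phenol stays protonated and neither the allylic carbonate nor the MOM acetal is attacked.

Step 14
Reactants: 19 (2E,4R)-6-(3-hydroxy-2,6-dimethylphenyl)-4-(methoxymethoxy)-4-methylhex-2-en-1-yl methyl carbonate
Product: 20 (4aR,5R,6R)-5-ethenyl-6-(methoxymethoxy)-1,4a,6-trimethyl-5,6,7,8-tetrahydronaphthalen-2(4aH)-one
Conditions: [Ir(cod)Cl]2 (4 mol%), L (8 mol%; L = (Sa)-1,1′-binaphthalene-2,2′-diyl N,N-bis[(S)-1-phenylethyl]phosphoramidite), n-PrNH2 (activation, then evaporated); Cs2CO3 (0.2 equiv), THF (0.01 M), 50 °C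
Reagents that add atoms: none
Why: Proposed new method: the cyclometalated iridium phosphoramidite catalyst ionises the allylic carbonate of 19 to an η3-allyl complex with loss of CO2 and methoxide, the methoxide (started by a little Cs2CO3) forms the phenolate, and the phenolate para carbon C10 attacks the substituted allyl terminus C9 anti to iridium, so that C9–C10 forms, ring B closes and, because C10 carries a methyl group, the ring stays dearomatised as the cross-conjugated dienone 20. The closest known reaction type is the iridium-catalysed intramolecular allylic dearomatisation of para-tethered phenols to spirocyclohexadienones; new here is the meta tether, which turns the alkylated para carbon into a ring-fusion atom. Ring B closes in a 6-exo mode with respect to the allyl unit (C9 in the ring, C11=C12 left outside as the vinyl group) through a chair-like transition state. C9 is set by the ligand, whose (Sa,Sc,Sc) antipode is selected from the empirical facial rule for linear (E)-allyl carbonates to give 9R, while the quaternary C8 centre, whose smaller OMOM group can point toward the metal, is expected to add only a small bias; C10 follows from C9 because the allyl unit sits equatorial in the chair, which places the C10 methyl axial and anti to H-9. The step needs branched over linear attack (usual for iridium and enforced here, since attack at C12 would close an eight-membered ring), carbon over oxygen alkylation (the meta oxygen cannot reach the allyl unit, and high dilution suppresses the intermolecular ether) and para over ortho carbon attack (both close a six-membered ring, but the ortho carbon C4 is screened by the ion-paired oxygen and would give the less stable linearly conjugated dienone).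

Step 15
Reactants: 20 (4aR,5R,6R)-5-ethenyl-6-(methoxymethoxy)-1,4a,6-trimethyl-5,6,7,8-tetrahydronaphthalen-2(4aH)-one
Product: 21 (4aR,5R,6R)-5-ethenyl-6-(methoxymethoxy)-1,4a,6-trimethyl-4,4a,5,6,7,8-hexahydronaphthalen-2(3H)-one
Conditions: [(Ph3P)CuH]6 (0.25 equiv), H2O (2 equiv), toluene, rt
Reagents that add atoms: none
Why: Copper hydride conjugate reduction, which adds hydride to the less substituted enone terminus C1 (a CH next to the quaternary C10) and not to the fully substituted C5 or the isolated vinyl group, the copper enolate being protonated at C2 by water to leave the 4-en-3-one.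

Step 16
Reactants: 21 (4aR,5R,6R)-5-ethenyl-6-(methoxymethoxy)-1,4a,6-trimethyl-4,4a,5,6,7,8-hexahydronaphthalen-2(3H)-one
Product: 23 (4aS,5R,6R,8aR)-5-ethenyl-6-(methoxymethoxy)-1,1,4a,6-tetramethyloctahydronaphthalen-2(1H)-one, via lithium enolate 22 (not isolated)
Conditions: Li, NH3(l)/THF, t-BuOH (1 equiv), −78 °C; isoprene; then MeI, −78 → −33 °C
Reagents that add atoms: iodomethane, CI
Why: Dissolving-metal (Birch-type) reduction of the enone and alkylation of the regiodefined enolate: protonation of the β-carbanion at C5 on its axial α-face gives the trans ring fusion and iodomethane then quaternises C4, while the isolated vinyl group and the MOM ether are inert to lithium in ammonia.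

Step 17
Reactants: 23 (4aS,5R,6R,8aR)-5-ethenyl-6-(methoxymethoxy)-1,1,4a,6-tetramethyloctahydronaphthalen-2(1H)-one; 24 2-bromoprop-1-ene
Product: 26 (4aS,5R,6R,8aR)-6-(methoxymethoxy)-1,1,4a,6-tetramethyl-5-(3-methylbut-3-en-1-yl)octahydronaphthalen-2(1H)-one, via B-alkyl-9-BBN borane 25 (not isolated)
Conditions: 9-BBN, THF, 0 °C → rt; then 24, Pd(dppf)Cl2 (5 mol%), aq K3PO4, DMF, 50 °C
Reagents that add atoms: none
Why: Anti-Markovnikov hydroboration of the vinyl group by 9-BBN (faster than reduction of the hindered, α-quaternary ketone) followed by B-alkyl Suzuki–Miyaura coupling with the alkenyl bromide attaches C13 with its methyl group and terminal methylene.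

Step 18
Reactants: 26 (4aS,5R,6R,8aR)-6-(methoxymethoxy)-1,1,4a,6-tetramethyl-5-(3-methylbut-3-en-1-yl)octahydronaphthalen-2(1H)-one
Product: 27 (4aS,5R,6R,8aR)-6-(methoxymethoxy)-1,1,4a,6-tetramethyl-5-(3-methylbut-3-en-1-yl)-1,4,4a,5,6,7,8,8a-octahydronaphthalen-2-yl trifluoromethanesulfonate
Conditions: KN(SiMe3)2, THF, −78 °C; PhNTf2, −78 → 0 °C
Reagents that add atoms: N-phenylbis(trifluoromethanesulfonimide), O=S(=O)(N(c1ccccc1)S(=O)(=O)C(F)(F)F)C(F)(F)F
Why: Enol triflate formation: the ketone can enolise only toward C2 because C4 is quaternary, and the potassium enolate is O-sulfonylated by the triflimide.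

Step 19
Reactants: 27 (4aS,5R,6R,8aR)-6-(methoxymethoxy)-1,1,4a,6-tetramethyl-5-(3-methylbut-3-en-1-yl)-1,4,4a,5,6,7,8,8a-octahydronaphthalen-2-yl trifluoromethanesulfonate
Product: 28 (4aS,5R,6R,8aR)-2-bromo-6-(methoxymethoxy)-1,1,4a,6-tetramethyl-5-(3-methylbut-3-en-1-yl)-1,4,4a,5,6,7,8,8a-octahydronaphthalene
Conditions: Ni(cod)2 (10 mol%), LiBr, DMA/THF, rt
Reagents that add atoms: lithium bromide, [Li+].[Br-]
Why: Nickel-catalysed triflate-to-halide exchange of an enol triflate (oxidative addition, triflate/bromide metathesis, C–Br reductive elimination) gives the bromoalkene without free bromine, so the isopropenyl group and the MOM ether are not touched.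

Step 20
Reactants: 28 (4aS,5R,6R,8aR)-2-bromo-6-(methoxymethoxy)-1,1,4a,6-tetramethyl-5-(3-methylbut-3-en-1-yl)-1,4,4a,5,6,7,8,8a-octahydronaphthalene
Product: 29 (1R,2R,4aR,8aS)-6-bromo-2,5,5,8a-tetramethyl-1-(3-methylbut-3-en-1-yl)-1,2,3,4,4a,5,8,8a-octahydronaphthalen-2-ol
Conditions: ZnBr2, n-PrSH, CH2Cl2, 0 °C
Reagents that add atoms: none
Why: Lewis acid/thiol cleavage of the MOM acetal (the thiol captures the methoxymethyl cation), a mild and fast deprotection that frees the tertiary alcohol without ionising the C8–O bond or touching either olefin.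

Step 21
Reactants: 29 (1R,2R,4aR,8aS)-6-bromo-2,5,5,8a-tetramethyl-1-(3-methylbut-3-en-1-yl)-1,2,3,4,4a,5,8,8a-octahydronaphthalen-2-ol; 30 3-bromoprop-1-ene
Product: 31 (1R,2R,4aR,8aS)-6-bromo-2,5,5,8a-tetramethyl-1-(3-methylbut-3-en-1-yl)-2-(prop-2-en-1-yloxy)-1,2,3,4,4a,5,8,8a-octahydronaphthalene
Conditions: KH, THF, 0 °C; 30, Bu4NI (cat.), 0 °C → rt
Reagents that add atoms: none
Why: Williamson etherification of the potassium tertiary alkoxide with the reactive allylic bromide; the bromoalkene is inert to base and no enolisable carbonyl group remains.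

Step 22
Reactants: 31 (1R,2R,4aR,8aS)-6-bromo-2,5,5,8a-tetramethyl-1-(3-methylbut-3-en-1-yl)-2-(prop-2-en-1-yloxy)-1,2,3,4,4a,5,8,8a-octahydronaphthalene
Product: 32 (5R,8R,9R,10S,13Z)-3-bromo-8,15-epoxylabda-2,13-diene (rings A and B as in 31; eight-membered ring C = C8–O–C15H2–C14H=C13(CH3)–C12H2–C11H2–C9)
Conditions: second-generation Grubbs catalyst RuCl2(NHC)(PCy3)(=CHPh) (NHC = 1,3-dimesitylimidazolidin-2-ylidene; 10 mol%), CH2Cl2 (2 mM), 40 °C
Reagents that add atoms: none
Why: Ring-closing olefin metathesis (release of ethene) between the allyl ether and the 1,1-disubstituted olefin, favoured by the gauche, diequatorial disposition of the C8 oxygen and the C9 chain on ring B; an eight-membered ring can hold only the Z olefin, and the hindered trisubstituted bromoalkene does not take part.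

Step 23
Reactants: 32 (5R,8R,9R,10S,13Z)-3-bromo-8,15-epoxylabda-2,13-diene
Product: 33 (5R,8R,9R,10S,13R,14S)-3-bromo-8,15:13,14-diepoxylabd-2-ene
Conditions: mCPBA, NaHCO3, CH2Cl2, 0 °C
Reagents that add atoms: 3-chloroperoxybenzoic acid, OOC(=O)c1cccc(Cl)c1
Why: Prilezhaev epoxidation: the peracid reacts with the electron-rich trisubstituted ring olefin rather than with the electron-poor bromoalkene and should approach the outer face of the oxocene, which folds toward the α-face to keep C15 anti to the axial C8 methyl group, so that oxygen is delivered to the face that gives 13R,14S.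

Step 24
Reactants: 33 (5R,8R,9R,10S,13R,14S)-3-bromo-8,15:13,14-diepoxylabd-2-ene
Product: 34 (3S,5R,8R,9R,10S,13R,14S)-3-bromo-8,15:13,14-diepoxylabdane (CNP0311742.2)
Conditions: Mn(dpm)3 (10 mol%), PhSiH3, t-BuOOH, i-PrOH, rt
Reagents that add atoms: none
Why: Metal-hydride hydrogen-atom-transfer hydrogenation of a haloalkene: the manganese hydride transfers a hydrogen atom to C2, and the resulting α-bromo C3 radical takes up the second hydrogen on its axial α-face, opposite to the axial 4β- and 10β-methyl groups, which leaves bromine equatorial (3S) while the epoxide, the ether and the C–Br bond are spared by the neutral conditions.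

**Compound list**

1 | 2-bromo-1,3-dimethylbenzene | Cc1cccc(C)c1Br | starting material
2 | 2-bromo-1,3-dimethyl-4-nitrobenzene | Cc1ccc([N+](=O)[O-])c(C)c1Br | intermediate
3 | 3-bromo-2,4-dimethylaniline | Cc1ccc(N)c(C)c1Br | intermediate
4 | 3-bromo-2,4-dimethylbenzenediazonium hydrogen sulfate | Cc1ccc([N+]#N)c(C)c1Br.OS(=O)(=O)[O-] | intermediate
5 | 3-bromo-2,4-dimethylphenol | Cc1ccc(O)c(C)c1Br | intermediate
6 | (3-bromo-2,4-dimethylphenoxy)tri(propan-2-yl)silane | Cc1ccc(O[Si](C(C)C)(C(C)C)C(C)C)c(C)c1Br | intermediate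
7 | but-3-en-2-ol (racemic) | CC(O)C=C | starting material
8 | 4-{2,6-dimethyl-3-[tri(propan-2-yl)silyloxy]phenyl}butan-2-one | CC(=O)CCc1c(C)ccc(O[Si](C(C)C)(C(C)C)C(C)C)c1C | intermediate
9 | triethyl phosphonoacetate | CCOC(=O)CP(=O)(OCC)OCC | starting material
10 | ethyl (2E)-5-{2,6-dimethyl-3-[tri(propan-2-yl)silyloxy]phenyl}-3-methylpent-2-enoate | CCOC(=O)/C=C(\C)CCc1c(C)ccc(O[Si](C(C)C)(C(C)C)C(C)C)c1C | intermediate
11 | (2E)-5-{2,6-dimethyl-3-[tri(propan-2-yl)silyloxy]phenyl}-3-methylpent-2-en-1-ol | OC/C=C(\C)CCc1c(C)ccc(O[Si](C(C)C)(C(C)C)C(C)C)c1C | intermediate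
12 | [(2R,3R)-3-(2-{2,6-dimethyl-3-[tri(propan-2-yl)silyloxy]phenyl}ethyl)-3-methyloxiran-2-yl]methanol | OC[C@H]1O[C@]1(C)CCc1c(C)ccc(O[Si](C(C)C)(C(C)C)C(C)C)c1C | intermediate
13 | (2S,3R)-3-(2-{2,6-dimethyl-3-[tri(propan-2-yl)silyloxy]phenyl}ethyl)-2-(iodomethyl)-3-methyloxirane | IC[C@H]1O[C@]1(C)CCc1c(C)ccc(O[Si](C(C)C)(C(C)C)C(C)C)c1C | intermediate
14 | (3R)-5-{2,6-dimethyl-3-[tri(propan-2-yl)silyloxy]phenyl}-3-methylpent-1-en-3-ol | Cc1ccc(O[Si](C(C)C)(C(C)C)C(C)C)c(C)c1CC[C@@](C)(O)C=C | intermediate
15 | (2Z)-but-2-ene-1,4-diol | OC/C=C\CO | starting material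
16 | (2Z)-but-2-ene-1,4-diyl dimethyl biscarbonate | COC(=O)OC/C=C\COC(=O)OC | intermediate
17 | (2E,4R)-6-{2,6-dimethyl-3-[tri(propan-2-yl)silyloxy]phenyl}-4-hydroxy-4-methylhex-2-en-1-yl methyl carbonate | Cc1ccc(O[Si](C(C)C)(C(C)C)C(C)C)c(C)c1CC[C@@](C)(O)/C=C/COC(=O)OC | intermediate
18 | (2E,4R)-6-{2,6-dimethyl-3-[tri(propan-2-yl)silyloxy]phenyl}-4-(methoxymethoxy)-4-methylhex-2-en-1-yl methyl carbonate | Cc1ccc(O[Si](C(C)C)(C(C)C)C(C)C)c(C)c1CC[C@@](C)(OCOC)/C=C/COC(=O)OC | intermediate
19 | (2E,4R)-6-(3-hydroxy-2,6-dimethylphenyl)-4-(methoxymethoxy)-4-methylhex-2-en-1-yl methyl carbonate | Cc1ccc(O)c(C)c1CC[C@@](C)(OCOC)/C=C/COC(=O)OC | intermediate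
20 | (4aR,5R,6R)-5-ethenyl-6-(methoxymethoxy)-1,4a,6-trimethyl-5,6,7,8-tetrahydronaphthalen-2(4aH)-one | CC1=C2CC[C@@](C)(OCOC)[C@H](C=C)[C@@]2(C)C=CC1=O | intermediate
21 | (4aR,5R,6R)-5-ethenyl-6-(methoxymethoxy)-1,4a,6-trimethyl-4,4a,5,6,7,8-hexahydronaphthalen-2(3H)-one | CC1=C2CC[C@@](C)(OCOC)[C@H](C=C)[C@@]2(C)CCC1=O | intermediate
22 | lithium (4aS,5R,6R,8aR)-5-ethenyl-6-(methoxymethoxy)-1,4a,6-trimethyl-3,4,4a,5,6,7,8,8a-octahydronaphthalen-2-olate | CC1=C(O[Li])CC[C@]2(C)[C@@H](C=C)[C@](C)(OCOC)CC[C@@H]12 | intermediate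
23 | (4aS,5R,6R,8aR)-5-ethenyl-6-(methoxymethoxy)-1,1,4a,6-tetramethyloctahydronaphthalen-2(1H)-one | CC1(C)C(=O)CC[C@]2(C)[C@@H](C=C)[C@](C)(OCOC)CC[C@@H]12 | intermediate
24 | 2-bromoprop-1-ene | CC(Br)=C | starting material
25 | B-alkyl-9-BBN adduct of 23 (9-borabicyclo[3.3.1]nonan-9-yl on the terminal carbon C12 of the former vinyl group; stereocentres as in 23) | CC1(C)C(=O)CC[C@]2(C)[C@@H](CCB3C4CCCC3CCC4)[C@](C)(OCOC)CC[C@@H]12 | intermediate
26 | (4aS,5R,6R,8aR)-6-(methoxymethoxy)-1,1,4a,6-tetramethyl-5-(3-methylbut-3-en-1-yl)octahydronaphthalen-2(1H)-one | CC1(C)C(=O)CC[C@]2(C)[C@@H](CCC(C)=C)[C@](C)(OCOC)CC[C@@H]12 | intermediate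
27 | (4aS,5R,6R,8aR)-6-(methoxymethoxy)-1,1,4a,6-tetramethyl-5-(3-methylbut-3-en-1-yl)-1,4,4a,5,6,7,8,8a-octahydronaphthalen-2-yl trifluoromethanesulfonate | CC1(C)C(OS(=O)(=O)C(F)(F)F)=CC[C@]2(C)[C@@H](CCC(C)=C)[C@](C)(OCOC)CC[C@@H]12 | intermediate
28 | (4aS,5R,6R,8aR)-2-bromo-6-(methoxymethoxy)-1,1,4a,6-tetramethyl-5-(3-methylbut-3-en-1-yl)-1,4,4a,5,6,7,8,8a-octahydronaphthalene | CC1(C)C(Br)=CC[C@]2(C)[C@@H](CCC(C)=C)[C@](C)(OCOC)CC[C@@H]12 | intermediate
29 | (1R,2R,4aR,8aS)-6-bromo-2,5,5,8a-tetramethyl-1-(3-methylbut-3-en-1-yl)-1,2,3,4,4a,5,8,8a-octahydronaphthalen-2-ol | CC1(C)C(Br)=CC[C@]2(C)[C@@H](CCC(C)=C)[C@](C)(O)CC[C@@H]12 | intermediate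
30 | 3-bromoprop-1-ene (allyl bromide) | C=CCBr | starting material
31 | (1R,2R,4aR,8aS)-6-bromo-2,5,5,8a-tetramethyl-1-(3-methylbut-3-en-1-yl)-2-(prop-2-en-1-yloxy)-1,2,3,4,4a,5,8,8a-octahydronaphthalene | CC1(C)C(Br)=CC[C@]2(C)[C@@H](CCC(C)=C)[C@](C)(OCC=C)CC[C@@H]12 | intermediate
32 | (5R,8R,9R,10S,13Z)-3-bromo-8,15-epoxylabda-2,13-diene (labdane numbering) | CC1(C)C(Br)=CC[C@]2(C)[C@H]3CC/C(C)=C\CO[C@]3(C)CC[C@@H]12 | intermediate
33 | (5R,8R,9R,10S,13R,14S)-3-bromo-8,15:13,14-diepoxylabd-2-ene (labdane numbering) | CC1(C)C(Br)=CC[C@]2(C)[C@H]3CC[C@@]4(C)O[C@H]4CO[C@]3(C)CC[C@@H]12 | intermediate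
34 | (3S,5R,8R,9R,10S,13R,14S)-3-bromo-8,15:13,14-diepoxylabdane, CNP0311742.2 | CC1(C)[C@@H](Br)CC[C@]2(C)[C@H]3CC[C@@]4(C)O[C@H]4CO[C@]3(C)CC[C@@H]12 | target

**Step count**

Total: 24 steps. Longest linear sequence: 23 steps (steps 1–9 and 11–24, from 1 to 34); step 10 is a one-step side branch.

**Steps most likely to fail**

1. Step 14 (proposed new method). The cyclisation may go through the ortho carbon C4 instead of the para carbon C10, may close on the wrong allyl face if ligand control and the C8 centre oppose each other, or may be overtaken by intermolecular O-allylation. The fallback uses known chemistry with reversed polarity, the phenol becoming the electrophile. It sets out from 14: cross-metathesis with allyltrimethylsilane (second-generation Hoveyda–Grubbs catalyst, CH2Cl2, 40 °C) should give the (3R,4E)-allylsilane F1. MOMCl and i-Pr2NEt then give its MOM ether F2, and Bu4NF buffered with AcOH frees the phenol F3. PhI(OAc)2 in (CF3)2CHOH at −20 °C oxidises the phenol, and the γ-carbon of the tethered allylsilane captures the para carbon (hypervalent-iodine oxidative dearomatisation with Hosomi–Sakurai-type allylation). This forms the same C9–C10 bond with loss of silicon and comes back to the route at 20. Only substrate control operates in this variant, so the C9/C10 diastereomers would be separated by chromatography.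

2. Step 24. The trisubstituted epoxide may be opened in the silane/alcohol medium, bromine may be lost from the radical intermediates, or hydrogen may be delivered to the equatorial face at C3. The fallback masks the epoxide and re-forms it last. It sets out from 33: LiCl and AcOH in THF should open the epoxide at the less substituted C14 with inversion to the chlorohydrin F5. The same Mn(dpm)3/PhSiH3/t-BuOOH hydrogenation, now on a substrate without an epoxide, should give the saturated 3-bromide chlorohydrin F6. K2CO3 in MeOH then recloses the epoxide by intramolecular Williamson displacement, a second inversion at C14, and the sequence comes back to the route at 34.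

3. Step 23. Facial selectivity may be poor, or the peracid may attack the other face if the oxocene prefers an extended rather than the folded conformation. The fallback delivers oxygen to the opposite face through a halohydrin. It sets out from 32: NBS in aqueous THF at 0 °C should place bromonium on the face the peracid prefers and water on the tertiary C13 from the other side, giving the bromohydrin F4. K2CO3 in MeOH then closes the epoxide by displacement of bromide with inversion at C14, so that the epoxide oxygen lies on the face not reached by direct epoxidation, and the sequence comes back to the route at 33.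

Further compounds
F1 | step 14 | (3R,4E)-1-{2,6-dimethyl-3-[tri(propan-2-yl)silyloxy]phenyl}-3-methyl-6-(trimethylsilyl)hex-4-en-3-ol | Cc1ccc(O[Si](C(C)C)(C(C)C)C(C)C)c(C)c1CC[C@@](C)(O)/C=C/C[Si](C)(C)C
F2 | step 14 | {(2E,4R)-6-{2,6-dimethyl-3-[tri(propan-2-yl)silyloxy]phenyl}-4-(methoxymethoxy)-4-methylhex-2-en-1-yl}trimethylsilane | Cc1ccc(O[Si](C(C)C)(C(C)C)C(C)C)c(C)c1CC[C@@](C)(OCOC)/C=C/C[Si](C)(C)C
F3 | step 14 | 3-[(3R,4E)-3-(methoxymethoxy)-3-methyl-6-(trimethylsilyl)hex-4-en-1-yl]-2,4-dimethylphenol | Cc1ccc(O)c(C)c1CC[C@@](C)(OCOC)/C=C/C[Si](C)(C)C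
F4 | step 23 | (5R,8R,9R,10S,13R,14R)-3,14-dibromo-8,15-epoxylabd-2-en-13-ol | CC1(C)C(Br)=CC[C@]2(C)[C@H]3CC[C@@](C)(O)[C@H](Br)CO[C@]3(C)CC[C@@H]12
F5 | step 24 | (5R,8R,9R,10S,13R,14R)-3-bromo-14-chloro-8,15-epoxylabd-2-en-13-ol | CC1(C)C(Br)=CC[C@]2(C)[C@H]3CC[C@@](C)(O)[C@H](Cl)CO[C@]3(C)CC[C@@H]12
F6 | step 24 | (3S,5R,8R,9R,10S,13R,14R)-3-bromo-14-chloro-8,15-epoxylabdan-13-ol | CC1(C)[C@@H](Br)CC[C@]2(C)[C@H]3CC[C@@](C)(O)[C@H](Cl)CO[C@]3(C)CC[C@@H]12
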